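## Structural features

Target 21 (C29H26O4) is a 19-membered macrocyclic bis(bibenzyl). Four benzene rings are joined in a cycle by two diaryl ether oxygens (ring A–O–ring B and ring C–O–ring D) and two CH2CH2 bridges (ring B–ring C and ring D–ring A). The ring atoms count as 3 + 1 + 4 + 2 + 3 + 1 + 3 + 2 = 19. Ring A is 1,3-linked and carries OMe ortho to its ether oxygen and para to its bridge carbon. Ring B is 1,4-linked. Ring C is 1,3-linked with a free OH ortho to its ether oxygen and para to its bridge. Ring D is 1,3-linked and carries nothing else. There is no stereocentre and no alkene in the target, so no stereocontrol is needed.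

The fragile points are the catechol-type ring C (oxidation under base and air) and, along the route, the aryl bromide and chloride (hydrogenolysis) and the ortho-silylaryl triflate (fluoride, alkoxide, nucleophiles). The real difficulty is twofold: closing a 19-membered ring, and making the ring C–O–ring D ether, because the oxygen-bearing carbon of ring D has no acceptor ortho or para to it. The ring A–O–ring B ether is easy by comparison, since ring B is para-substituted by a carbon that can be a formyl group.

The key step exploits ring D numbered from its bridge carbon: C3 (the future C–O carbon) and C4 can be generated as an aryne, and C5, which bears hydrogen in the target, can hold a chlorine that polarises the triple bond and is later exchanged for hydrogen. The seco precursor 18 and the macrocycle 19 were checked atom by atom against this plan (ring size, 1,3,5-pattern of bridge, oxygen and chlorine on ring D) and are consistent with it.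

## Logic of the disconnections

**21 ⇒ 19 (through 20).** The C–H bond at ring D C5 is traced back to C–Cl and the ring C O–H para to the bridge to O–CH2Ph. Chlorine is the regiochemical control element of the ring closure, and the benzyl group ensures that ring C offers only one phenoxide. Both go by hydrogenolysis in one flask, so the two auxiliaries cost a single operation. The forward step must cleave an unactivated aryl chloride and a benzyl ether without touching the diaryl ethers; the amine that promotes C–Cl cleavage is added only after the benzyl group has gone, because amines slow benzyl ether hydrogenolysis on palladium.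

**19 ⇒ 18.** The bond between the ring C oxygen (ortho to the benzyloxy group) and ring D C3 is cut. Addition–elimination is not possible at this carbon, whereas an aryne makes it electrophilic without any acceptor. The cut opens the macrocycle to a linear compound held together only by robust ether and CH2CH2 links. The forward step demands attack at the aryne carbon remote from chlorine, protonation of the ortho-chloroaryl anion before chloride is lost, and intramolecular capture. Slow liberation of fluoride alone does not secure the last point, since every precursor molecule carries its own phenol; 18 is therefore fed slowly into the fluoride so that its stationary concentration stays low.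

**18 ⇒ 14.** The ring D C–Si and O–S bonds are cut. The silylaryl triflate is the most sensitive function of the route and is installed last, from an ordinary ortho-bromophenol. The ring C phenol needs no protecting group of its own: it is silylated together with the ring D phenol and set free again at work-up. The forward step needs bromine–lithium exchange that spares chlorine and the O–Si bonds, and only the ring D oxygen may be an oxide when the triflating agent is added.

**14 ⇒ 12 (through 13).** Both CH2–CH2 bridges are traced back to CH=CH and the ring D O–H to its methoxymethyl acetal. This turns bridge construction into olefination, whose alkene geometry is irrelevant, and keeps the acidic ring D phenol masked through the basic steps. The reduction must saturate two stilbene double bonds without hydrogenolysis of C–Br, C–Cl or O–benzyl, which calls for diimide and excludes palladium.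

**12 ⇒ 8 + 11.** The double bond between ring B and ring C is cut. Ring C arrives as a phosphonium salt with its phenol free. The ylide must therefore be formed with two equivalents of base; the phenoxide is meta to the ylide carbon and does not interfere.

**8 ⇒ 6 + 7.** The bond between the ring A oxygen and ring B is cut. The para-formyl group of 7 activates the displacement and is at once the handle for the next olefination. Because the benzylic carbon of ring A is already an alkene at this stage, no dialdehyde with two similar formyl groups ever arises. The ring D phenol must be masked and its halogens must be inert to carbonate in hot DMF.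

**6 ⇒ 5 + 3.** The double bond between ring A and ring D is cut. Ring D is the aldehyde partner because a benzylic ylide para to a phenoxide would be unusable; the ring D oxygen is therefore an acetal.

**11 ⇒ 10 ⇒ 9; 5 ⇒ 4; 3 ⇒ 2 ⇒ 1.** These cut the C–P bonds, return the benzylic alcohol of 10 to the aldehyde, and remove the acetal and the ring bromine. All end at purchasable compounds. The only selectivity question is the bromination, which has a single open position ortho to the hydroxyl.

## Other disconnections considered

**Alternative 1:** The same ring C–O–ring D bond is cut with reversed polarity: the ring D oxygen is the nucleophile and a ring C carbon ortho to a formyl group the electrophile. In the forward direction the seco phenol A1, whose ring C is a 2-fluorobenzaldehyde unit, would be closed with Cs2CO3 in DMF at high dilution to the macrocyclic aldehyde A2. A Dakin/Baeyer–Villiger oxidation and formate hydrolysis would then convert the formyl group into the ring C hydroxyl of 21.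
- In its favour: macrocyclisation by addition–elimination is standard for diaryl ether macrocycles. The fluorine fixes the site of bond formation, so no regiochemical question exists. The activating group is a latent form of an oxygen the target needs anyway, so neither a directing halogen nor a benzyl ether is carried. No organolithium, triflic anhydride or fluoride-sensitive intermediate is required.
- Against it: an ortho-formyl group activates fluoride displacement only moderately, so the closure needs prolonged heating with carbonate. The ring C formyl group must be masked or introduced late, since it would compete in the olefinations that build the bridges. The peracid must act on a molecule with four electron-rich rings.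
- Comparison: on structure the alternative is the better plan, since all but one carbon of its activating group ends in the target. On mechanism it is the better in certainty, because it rests on known reactivity throughout, whereas the aryne closure is faster, runs at lower temperature and needs no acceptor on either ring. In step count the two are about equal: masking the formyl group and the oxidation offset the bromination, acetal and silyl triflate operations.

**Alternative 2:** The bond between the ring B oxygen and the ring A carbon ortho to the ring A oxygen is cut. Forward, anodic oxidation of the seco bisphenol A3 (ring A a 2,6-dibromo-4-alkylphenol, ring B a 2,6-dichloro-4-alkylphenol) followed by zinc and acetic acid would give the halogenated macrocyclic phenol A4. O-methylation and hydrogenolysis of one bromine, two chlorines and the benzyl group would lead to 21.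
- In its favour: no acceptor group, no metal catalyst and no protecting group on the two reacting phenols are needed. The halogens block the other reactive positions, and the bromine at the coupling carbon leaves in the reductive stage. The reaction runs at room temperature.
- Against it: it spends the key step on the ether that is the easy one in this target (step 5 of the chosen route), so the unactivated ring D ether still has to be made beforehand by other means. Ring A must be a free phenol at the coupling, which adds a methylation. Four halogens must be introduced and three removed. The anode must distinguish two phenols and the electron-rich dialkoxy ring C, and phenoxy radical or cation coupling tends to give C–C and O–C dimers and oligomers.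
- Comparison: on structure the chosen plan addresses the harder bond. On mechanism both closures pass through short-lived intermediates and must be kept intramolecular. In step count the alternative is longer by two halogenations and the methylation. It is the equal of the chosen plan in its final step, since both merge dehalogenation with debenzylation, and the better in needing no strongly basic or organometallic reagent.

**Alternative 3:** An aryl–carbon bond of the ring B–ring C bridge is cut, which contracts the ring retrosynthetically to the 18-membered diaryl ketone A5. Forward, A5 would be converted into the 1,1-diaryl-2,2-dibromoethene A6, and n-BuLi would trigger a Fritsch–Buttenberg–Wiechell rearrangement to the macrocyclic diarylalkyne A7. Hydrogenation would saturate the alkyne and remove the benzyl group to give 21.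
- In its favour: the rearrangement of diaryl dibromoethenes to diarylalkynes is well established in open-chain cases. Whichever aryl group migrates, the same alkyne results, so migratory aptitude is no selectivity problem.
- Against it: the rearrangement closes no ring. The macrocycle, including the unactivated ring D ether, must already exist in A5, so the central problem is only postponed. Dibromo-olefination of a hindered, electron-rich diaryl ketone is sluggish. A7 holds a linear C–C≡C–C unit between a para-linked and a meta-linked ring, and this strain should slow the 1,2-shift relative to protonation or dimerisation of the carbenoid. n-BuLi must spare the benzyl ether.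
- Comparison: on structure the alternative works on a bridge that olefination makes without difficulty. On mechanism both plans rely on high-energy intermediates, the carbenoid on firmer precedent for acyclic cases but not for a ring expansion of this kind. In step count it is clearly longer: ketone, olefination and rearrangement come on top of a separate macrocyclisation. It is the equal or the better of the chosen plan in its final step, which needs no carbon–halogen cleavage.

Key step: step 11

Assumption: 4 (the NaBH4 reduction product of isovanillin) is taken as a purchased material, and the alkenes 6, 8 and 12 are carried as mixtures of geometric isomers because both double bonds are saturated in step 9.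

## Route

Step 1
Reactants: 1 3-chloro-4-hydroxybenzaldehyde
Product: 2 3-bromo-5-chloro-4-hydroxybenzaldehyde
Conditions: Br2 (1.05 equiv), NaOAc, AcOH, rt
Reagents that add atoms: bromine, BrBr
Why: Electrophilic aromatic bromination; the hydroxyl directs ortho, the para position is blocked by the formyl group, and the only open ortho carbon is also meta to the formyl group, so a single product should form.

Step 2
Reactants: 2 3-bromo-5-chloro-4-hydroxybenzaldehyde
Product: 3 3-bromo-5-chloro-4-(methoxymethoxy)benzaldehyde
Conditions: MOMCl, K2CO3, DMF, 0 °C → rt
Reagents that add atoms: chloromethyl methyl ether, COCCl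
Why: O-alkylation of the acidic phenoxide (Williamson-type acetal formation); the acetal keeps the aldehyde electrophilic for the Wittig reaction, is stable to the bases of steps 4, 5 and 8 and leaves with acid.

Step 3
Reactants: 4 3-hydroxy-4-methoxybenzyl alcohol
Product: 5 (3-hydroxy-4-methoxybenzyl)triphenylphosphonium bromide
Conditions: PPh3·HBr, MeCN, reflux
Reagents that add atoms: triphenylphosphine hydrobromide, Br.c1ccc(cc1)P(c1ccccc1)c1ccccc1
Why: Acid-mediated substitution of an electron-rich benzylic alcohol by triphenylphosphine (phosphonium salt formation); the phenol is inert and water is the only by-product.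

Step 4
Reactants: 5 (3-hydroxy-4-methoxybenzyl)triphenylphosphonium bromide; 3 3-bromo-5-chloro-4-(methoxymethoxy)benzaldehyde
Product: 6 5-[2-(3-bromo-5-chloro-4-(methoxymethoxy)phenyl)ethenyl]-2-methoxyphenol (E/Z mixture)
Conditions: 5, KOtBu (2.2 equiv), THF, 0 °C; then 3, 0 °C → rt
Reagents that add atoms: none
Why: Wittig olefination; the second equivalent of base forms the phenoxide, which is meta to the ylide carbon and neither quenches nor conjugates with it, and the alkene geometry is irrelevant because the bond is saturated in step 9.

Step 5
Reactants: 6 5-[2-(3-bromo-5-chloro-4-(methoxymethoxy)phenyl)ethenyl]-2-methoxyphenol; 7 4-fluorobenzaldehyde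
Product: 8 4-{5-[2-(3-bromo-5-chloro-4-(methoxymethoxy)phenyl)ethenyl]-2-methoxyphenoxy}benzaldehyde (E/Z mixture)
Conditions: 7 (1.3 equiv), K2CO3, DMF, 100 °C
Reagents that add atoms: none
Why: Nucleophilic aromatic substitution (SNAr) activated by the para-formyl group; the ring A phenoxide is the only nucleophile, the ring D halogens carry no activating group, and the acetal is stable to carbonate.

Step 6
Reactants: 9 4-(benzyloxy)-3-hydroxybenzaldehyde
Product: 10 4-(benzyloxy)-3-hydroxybenzyl alcohol
Conditions: NaBH4, MeOH, 0 °C
Reagents that add atoms: none
Why: Hydride reduction of the aldehyde; phenol and benzyl ether are untouched.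

Step 7
Reactants: 10 4-(benzyloxy)-3-hydroxybenzyl alcohol
Product: 11 [4-(benzyloxy)-3-hydroxybenzyl]triphenylphosphonium bromide
Conditions: PPh3·HBr, MeCN, reflux
Reagents that add atoms: triphenylphosphine hydrobromide, Br.c1ccc(cc1)P(c1ccccc1)c1ccccc1
Why: Phosphonium salt formation as in step 3; the para-benzyloxy group assists ionisation of the benzylic alcohol, and the one equivalent of HBr is consumed in the salt, so the benzyl ether should survive.

Step 8
Reactants: 8 4-{5-[2-(3-bromo-5-chloro-4-(methoxymethoxy)phenyl)ethenyl]-2-methoxyphenoxy}benzaldehyde; 11 [4-(benzyloxy)-3-hydroxybenzyl]triphenylphosphonium bromide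
Product: 12 2-(benzyloxy)-5-{2-[4-(5-{2-[3-bromo-5-chloro-4-(methoxymethoxy)phenyl]ethenyl}-2-methoxyphenoxy)phenyl]ethenyl}phenol (mixture of alkene isomers)
Conditions: 11, KOtBu (2.2 equiv), THF, 0 °C; then 8, 0 °C → rt
Reagents that add atoms: none
Why: Wittig olefination with a phenoxide-bearing ylide as in step 4; aryl halides, acetal and the first stilbene are inert to the ylide.

Step 9
Reactants: 12 2-(benzyloxy)-5-{2-[4-(5-{2-[3-bromo-5-chloro-4-(methoxymethoxy)phenyl]ethenyl}-2-methoxyphenoxy)phenyl]ethenyl}phenol
Product: 14 4-{2-[3-(4-{2-[4-(benzyloxy)-3-hydroxyphenyl]ethyl}phenoxy)-4-methoxyphenyl]ethyl}-2-bromo-6-chlorophenol, via methoxymethyl ether bis(bibenzyl) 13 (not isolated)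
Conditions: TsNHNH2 (excess, in portions), NaOAc, DME/H2O, reflux; extractive work-up, then 3 M HCl, MeOH/THF, 50 °C
Reagents that add atoms: none
Why: Diimide, formed by thermal loss of sulfinate from the hydrazide, delivers H2 to C=C by concerted syn transfer and cannot cleave C–Br, C–Cl or O–benzyl bonds, which palladium would attack; acid methanolysis then removes the acetal while benzyl and diaryl ethers stay.

Step 10
Reactants: 14 4-{2-[3-(4-{2-[4-(benzyloxy)-3-hydroxyphenyl]ethyl}phenoxy)-4-methoxyphenyl]ethyl}-2-bromo-6-chlorophenol
Product: 18 4-{2-[3-(4-{2-[4-(benzyloxy)-3-hydroxyphenyl]ethyl}phenoxy)-4-methoxyphenyl]ethyl}-2-chloro-6-(trimethylsilyl)phenyl trifluoromethanesulfonate, via bis(trimethylsilyl) ether 15 (not isolated), via lithium 2-silylphenoxide 16 (not isolated), via ring C silyl ether of the triflate 17 (not isolated)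
Conditions: HMDS, THF, reflux, then evaporation; n-BuLi (1.05 equiv), THF, −100 → −80 °C; Tf2O, −100 → −78 °C; then 1 M HCl, THF, rt
Reagents that add atoms: hexamethyldisilazane, C[Si](C)(C)N[Si](C)(C)C; trifluoromethanesulfonic anhydride, O=S(=O)(OS(=O)(=O)C(F)(F)F)C(F)(F)F
Why: O-silylation, bromine–lithium exchange, 1,3-retro-Brook shift of silicon from oxygen to the lithiated carbon and triflation of the resulting phenoxide; exchange at −100 °C is faster than attack of n-BuLi on O–Si or C–Cl, and only ring D carries an oxide when Tf2O is added. The ring C phenol is masked in the same operation as its trimethylsilyl ether, which dilute acid removes at work-up without touching the C–Si bond or the triflate.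

Step 11
Reactants: 18 4-{2-[3-(4-{2-[4-(benzyloxy)-3-hydroxyphenyl]ethyl}phenoxy)-4-methoxyphenyl]ethyl}-2-chloro-6-(trimethylsilyl)phenyl trifluoromethanesulfonate
Product: 19 19-membered macrocycle with the ring C benzyl ether and chlorine on ring D meta to both the new ether oxygen and the bridge
Conditions: CsF (6 equiv), MeCN, 50 °C; 18 in MeCN added by syringe pump over 16 h (final 1 mM)
Reagents that add atoms: none
Why: Proposed new method: fluoride attacks the trimethylsilyl group of ring D, the aryl anion expels triflate from the neighbouring carbon, and a 3-chloroaryne results whose triple bond lies between the former C–Si and C–OTf carbons with chlorine next to the latter. The ring C phenol, deprotonated by CsF, adds to the aryne carbon remote from chlorine; the charge then develops beside the σ-withdrawing C–Cl bond, the ground-state distortion of a 3-haloaryne makes the remote carbon the more electrophilic one, and the bulk of chlorine acts in the same direction. The ortho-chloroaryl anion should be protonated by bifluoride or acetonitrile before chloride can be lost. The closest known reaction type is the intermolecular O-arylation of phenols by arynes from ortho-silylaryl triflates with CsF in acetonitrile, with regiocontrol by a 3-halogen; new is its use to close a macrocycle. The 19-membered ring closes by end-to-end capture, formally an exo-dig closure in which the second aryne carbon stays outside the ring. No stereocentre is formed. The step needs regioselectivity (secured by chlorine), intramolecular over intermolecular capture (secured by feeding 18 slowly into the warm CsF suspension so that its stationary concentration stays well below 1 mM), and chemoselectivity for the phenoxide (the other ring C oxygen is benzylated and dissolved fluoride is scarce).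

Step 12
Reactants: 19 19-membered macrocycle with the ring C benzyl ether and chlorine on ring D
Product: 21 CNP0132125.0, via debenzylated chloro macrocycle 20 (not isolated)
Conditions: H2 (1 atm), 10% Pd/C, MeOH/EtOAc, rt; then Et3N (3 equiv), H2, rt
Reagents that add atoms: none
Why: Hydrogenolysis of the benzyl ether followed in the same flask by base-promoted hydrodechlorination on palladium; the amine traps HCl and accelerates C–Cl cleavage and is held back until debenzylation is complete because amines retard benzyl ether cleavage. Diaryl ethers, the methoxy group and the benzylic CH2 groups are stable.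

## Compound list

1 | 3-chloro-4-hydroxybenzaldehyde | O=Cc1ccc(O)c(Cl)c1 | starting material
2 | 3-bromo-5-chloro-4-hydroxybenzaldehyde | O=Cc1cc(Cl)c(O)c(Br)c1 | intermediate
3 | 3-bromo-5-chloro-4-(methoxymethoxy)benzaldehyde | COCOc1c(Cl)cc(C=O)cc1Br | intermediate
4 | 3-hydroxy-4-methoxybenzyl alcohol (isovanillyl alcohol) | COc1ccc(CO)cc1O | starting material
5 | (3-hydroxy-4-methoxybenzyl)triphenylphosphonium bromide | COc1ccc(C[P+](c2ccccc2)(c2ccccc2)c2ccccc2)cc1O.[Br-] | intermediate
6 | 5-[2-(3-bromo-5-chloro-4-(methoxymethoxy)phenyl)ethenyl]-2-methoxyphenol, E/Z mixture | COCOc1c(Cl)cc(C=Cc2ccc(OC)c(O)c2)cc1Br | intermediate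
7 | 4-fluorobenzaldehyde | O=Cc1ccc(F)cc1 | starting material
8 | 4-{5-[2-(3-bromo-5-chloro-4-(methoxymethoxy)phenyl)ethenyl]-2-methoxyphenoxy}benzaldehyde, E/Z mixture | COCOc1c(Cl)cc(C=Cc2ccc(OC)c(Oc3ccc(C=O)cc3)c2)cc1Br | intermediate
9 | 4-(benzyloxy)-3-hydroxybenzaldehyde | O=Cc1ccc(OCc2ccccc2)c(O)c1 | starting material
10 | 4-(benzyloxy)-3-hydroxybenzyl alcohol | OCc1ccc(OCc2ccccc2)c(O)c1 | intermediate
11 | [4-(benzyloxy)-3-hydroxybenzyl]triphenylphosphonium bromide | Oc1cc(C[P+](c2ccccc2)(c2ccccc2)c2ccccc2)ccc1OCc1ccccc1.[Br-] | intermediate
12 | 2-(benzyloxy)-5-{2-[4-(5-{2-[3-bromo-5-chloro-4-(methoxymethoxy)phenyl]ethenyl}-2-methoxyphenoxy)phenyl]ethenyl}phenol, mixture of alkene isomers | COCOc1c(Cl)cc(C=Cc2ccc(OC)c(Oc3ccc(C=Cc4ccc(OCc5ccccc5)c(O)c4)cc3)c2)cc1Br | intermediate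
13 | 2-(benzyloxy)-5-{2-[4-(5-{2-[3-bromo-5-chloro-4-(methoxymethoxy)phenyl]ethyl}-2-methoxyphenoxy)phenyl]ethyl}phenol | COCOc1c(Cl)cc(CCc2ccc(OC)c(Oc3ccc(CCc4ccc(OCc5ccccc5)c(O)c4)cc3)c2)cc1Br | intermediate
14 | 4-{2-[3-(4-{2-[4-(benzyloxy)-3-hydroxyphenyl]ethyl}phenoxy)-4-methoxyphenyl]ethyl}-2-bromo-6-chlorophenol | Oc1c(Cl)cc(CCc2ccc(OC)c(Oc3ccc(CCc4ccc(OCc5ccccc5)c(O)c4)cc3)c2)cc1Br | intermediate
15 | bis(trimethylsilyl) ether of 14 (both phenol oxygens silylated) | C[Si](C)(C)Oc1c(Cl)cc(CCc2ccc(OC)c(Oc3ccc(CCc4ccc(OCc5ccccc5)c(O[Si](C)(C)C)c4)cc3)c2)cc1Br | intermediate
16 | lithium 2-chloro-6-(trimethylsilyl)phenoxide of ring D, ring C oxygen still as trimethylsilyl ether | [Li+].[O-]c1c(Cl)cc(CCc2ccc(OC)c(Oc3ccc(CCc4ccc(OCc5ccccc5)c(O[Si](C)(C)C)c4)cc3)c2)cc1[Si](C)(C)C | intermediate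
17 | ring C O-trimethylsilyl ether of 18 | C[Si](C)(C)c1cc(CCc2ccc(OC)c(Oc3ccc(CCc4ccc(OCc5ccccc5)c(O[Si](C)(C)C)c4)cc3)c2)cc(Cl)c1OS(=O)(=O)C(F)(F)F | intermediate
18 | 4-{2-[3-(4-{2-[4-(benzyloxy)-3-hydroxyphenyl]ethyl}phenoxy)-4-methoxyphenyl]ethyl}-2-chloro-6-(trimethylsilyl)phenyl trifluoromethanesulfonate | C[Si](C)(C)c1cc(CCc2ccc(OC)c(Oc3ccc(CCc4ccc(OCc5ccccc5)c(O)c4)cc3)c2)cc(Cl)c1OS(=O)(=O)C(F)(F)F | intermediate
19 | 19-membered macrocycle, ring C benzyl ether, ring D chlorine meta to ether oxygen and bridge | COc1ccc2cc1Oc1ccc(cc1)CCc1ccc(OCc3ccccc3)c(c1)Oc1cc(Cl)cc(c1)CC2 | intermediate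
20 | 19-membered macrocycle, ring C free phenol, ring D chlorine | COc1ccc2cc1Oc1ccc(cc1)CCc1ccc(O)c(c1)Oc1cc(Cl)cc(c1)CC2 | intermediate
21 | CNP0132125.0, macrocyclic bis(bibenzyl) phenol | COc1ccc2cc1Oc1ccc(cc1)CCc1ccc(O)c(c1)Oc1cccc(c1)CC2 | target

## Step count and least certain steps

Total: 12 steps; steps 9, 10 and 12 each combine operations in one flask. Longest linear sequence: 9 steps (1, 2, 4, 5, 8, 9, 10, 11, 12).

**Step 11 (key step, Proposed new method).** Most likely to go wrong:
- intermolecular capture of the aryne by the phenoxide of a second molecule, which leads to oligomerisation, because the addition is nearly barrierless and unselective;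
- addition at the chlorine-flanked carbon, which would close a 20-membered isomer;
- loss of chloride from the ortho-chloroaryl anion, giving a second aryne;
- trapping of the aryne by fluoride.

Fallback with known chemistry, setting out from 5 and coming back at 21:
- Wittig reaction of 5 (KOtBu, THF) with purchased 3-bromobenzaldehyde (O=Cc1cccc(Br)c1) would give 5-[2-(3-bromophenyl)ethenyl]-2-methoxyphenol F1.
- SNAr with 7 (K2CO3, DMF) would give 4-{5-[2-(3-bromophenyl)ethenyl]-2-methoxyphenoxy}benzaldehyde F2.
- Wittig reaction with 11 would give the bis-stilbene phenol F3, and diimide reduction the seco aryl bromide F4.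
- An intramolecular Ullmann ether synthesis (CuI, copper monoiodide; N,N-dimethylglycine; Cs2CO3; 1,4-dioxane; 100 °C; 5 mM) would close the ring to the chlorine-free macrocyclic benzyl ether F5.
- Hydrogenolysis (H2, 10% Pd/C) would give 21.

**Step 10.** Most likely to go wrong: cleavage of the ring C O–Si bond by n-BuLi or silyl scrambling between the two oxygens, so that ring C is triflated as well; or incomplete retro-Brook shift before Tf2O arrives.

Fallback, setting out from 13 (isolated after the diimide stage of step 9) and coming back at 19:
- TBSCl and imidazole would give the ring C tert-butyldimethylsilyl ether F6.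
- ZnBr2 and n-PrSH in CH2Cl2 would cleave the acetal only and give the ring D phenol F7.
- The silylation, retro-Brook and triflation sequence of step 10 would give the silylaryl triflate F8 with ring C still silylated.
- Under the conditions of step 11, with one equivalent of tert-butanol as proton donor, CsF would free the ring C phenoxide in the flask and generate the aryne, giving 19.

**Step 9.** Most likely to go wrong: incomplete saturation of the trans-stilbene units, because diimide reacts slowly with conjugated alkenes and is lost by disproportionation. Fallback, setting out from 12 and coming back at 13: homogeneous hydrogenation (H2, 4 atm, RhCl(PPh3)3, toluene/EtOH, 50 °C), which saturates disubstituted alkenes but spares aryl halides and benzyl ethers, followed by the same acid treatment to 14.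

**Step 12.** Most likely to go wrong: stalling of C–Cl hydrogenolysis on the poorly activated ring D, or slow debenzylation once amine is present. Fallback, setting out from 19 and coming back at 21: debenzylation with BCl3 and pentamethylbenzene (CH2Cl2, −78 °C) to isolated 20, then homogeneous hydrodechlorination (Pd(OAc)2, polymethylhydrosiloxane, aqueous KF, THF, rt).

## Further compounds

F1 | step 11 | 5-[2-(3-bromophenyl)ethenyl]-2-methoxyphenol, E/Z mixture | COc1ccc(C=Cc2cccc(Br)c2)cc1O
F2 | step 11 | 4-{5-[2-(3-bromophenyl)ethenyl]-2-methoxyphenoxy}benzaldehyde, E/Z mixture | COc1ccc(C=Cc2cccc(Br)c2)cc1Oc1ccc(C=O)cc1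
F3 | step 11 | 2-(benzyloxy)-5-{2-[4-(5-{2-[3-bromophenyl]ethenyl}-2-methoxyphenoxy)phenyl]ethenyl}phenol, mixture of alkene isomers | COc1ccc(C=Cc2cccc(Br)c2)cc1Oc1ccc(C=Cc2ccc(OCc3ccccc3)c(O)c2)cc1
F4 | step 11 | 2-(benzyloxy)-5-{2-[4-(5-{2-[3-bromophenyl]ethyl}-2-methoxyphenoxy)phenyl]ethyl}phenol | COc1ccc(CCc2cccc(Br)c2)cc1Oc1ccc(CCc2ccc(OCc3ccccc3)c(O)c2)cc1
F5 | step 11 | 19-membered macrocycle with ring C benzyl ether and unsubstituted ring D | COc1ccc2cc1Oc1ccc(cc1)CCc1ccc(OCc3ccccc3)c(c1)Oc1cccc(c1)CC2
F6 | step 10 | ring C tert-butyldimethylsilyl ether of 13 | COCOc1c(Cl)cc(CCc2ccc(OC)c(Oc3ccc(CCc4ccc(OCc5ccccc5)c(O[Si](C)(C)C(C)(C)C)c4)cc3)c2)cc1Br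
F7 | step 10 | ring C tert-butyldimethylsilyl ether of 14 (ring D phenol free) | Oc1c(Cl)cc(CCc2ccc(OC)c(Oc3ccc(CCc4ccc(OCc5ccccc5)c(O[Si](C)(C)C(C)(C)C)c4)cc3)c2)cc1Br
F8 | step 10 | ring C tert-butyldimethylsilyl ether of 18 | C[Si](C)(C)c1cc(CCc2ccc(OC)c(Oc3ccc(CCc4ccc(OCc5ccccc5)c(O[Si](C)(C)C(C)(C)C)c4)cc3)c2)cc(Cl)c1OS(=O)(=O)C(F)(F)F
F0 | step 9 | none | none
F0 | step 12 | none | none
A1 | alternative 1 | seco phenol with ring D 3-hydroxyphenyl and ring C 2-fluorobenzaldehyde unit | COc1ccc(CCc2cccc(O)c2)cc1Oc1ccc(CCc2ccc(C=O)c(F)c2)cc1
A2 | alternative 1 | macrocycle with formyl group in place of the ring C hydroxyl | COc1ccc2cc1Oc1ccc(cc1)CCc1ccc(C=O)c(c1)Oc1cccc(c1)CC2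
A3 | alternative 2 | seco bisphenol with ring A 2,6-dibromophenol and ring B 2,6-dichlorophenol | Oc1c(Br)cc(CCc2cccc(Oc3cc(CCc4cc(Cl)c(O)c(Cl)c4)ccc3OCc3ccccc3)c2)cc1Br
A4 | alternative 2 | macrocycle with ring A hydroxyl and bromine, ring B dichloride, ring C benzyl ether | Oc1c(Br)cc2cc1Oc1c(Cl)cc(cc1Cl)CCc1ccc(OCc3ccccc3)c(c1)Oc1cccc(c1)CC2
A5 | alternative 3 | 18-membered macrocyclic diaryl ketone between rings B and C | COc1ccc2cc1Oc1ccc(cc1)C(=O)c1ccc(OCc3ccccc3)c(c1)Oc1cccc(c1)CC2
A6 | alternative 3 | macrocyclic 1,1-diaryl-2,2-dibromoethene | COc1ccc2cc1Oc1ccc(cc1)C(=C(Br)Br)c1ccc(OCc3ccccc3)c(c1)Oc1cccc(c1)CC2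
A7 | alternative 3 | 19-membered macrocyclic diarylalkyne between rings B and C | COc1ccc2cc1Oc1ccc(cc1)C#Cc1ccc(OCc3ccccc3)c(c1)Oc1cccc(c1)CC2
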